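**Strategy.** Everything rests on reading the 1H-pyran ring (C1, O2, C3, C4, C4a, C8a; isochromene numbering) as the dehydrated cyclic hemiketal of an open δ-hydroxy ene-1,5-dione: disconnection O2–C3. The key step exploits two features. The carbocycle locks the C8a=C4a alkene so that the C1 carbinol faces the C3 ketone, and C4–H2 is doubly activated by C3=O and the C8 enone. One acid treatment of the open precursor removes a silyl ether, two MOM ethers and a tert-butyl ester, closes O2–C3 and dehydrates to the push–pull dienol ether. The precursor is assembled from (S)-carvone, a hindered benzoic acid (epoxide opening) and a silyl dienol ether (palladium coupling).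

Key step: step 16

Remark: all intermediates carry the isochromene numbering of the target. α is the ring face that bears the isopropenyl group and β is the other face. Compounds 1, 6, 7 and 10 are taken as commercially available. C8a epimers of 11–18 converge at 19.

Step 1
Reactants: 1 5-methylpyrogallol
Product: 2 2,3,4-trihydroxy-6-methylbenzoic acid
Conditions: KHCO3, H2O, CO2 (1 atm), 100 °C; then aq HCl, 0 °C
Reagents that add atoms: potassium hydrogen carbonate [K+].OC([O-])=O
Why: Kolbe–Schmitt carboxylation should occur ortho to a phenoxide, and the two open ring positions are equivalent by symmetry, so only one acid can form.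

Step 2
Reactants: 2 2,3,4-trihydroxy-6-methylbenzoic acid
Product: 3 methoxymethyl 2-hydroxy-3,4-bis(methoxymethoxy)-6-methylbenzoate
Conditions: MOMCl (3.3 equiv), i-Pr2NEt, CH2Cl2, 0 °C to rt
Reagents that add atoms: chloromethyl methyl ether COCCl
Why: Williamson-type alkylation should take the carboxylate and the 3- and 4-phenols, while the 2-OH is held back by its hydrogen bond to the ester carbonyl.

Step 3
Reactants: 3 methoxymethyl 2-hydroxy-3,4-bis(methoxymethoxy)-6-methylbenzoate
Product: 4 methoxymethyl 2-methoxy-3,4-bis(methoxymethoxy)-6-methylbenzoate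
Conditions: MeI, K2CO3, DMF, 40 °C
Reagents that add atoms: iodomethane CI
Why: Williamson O-methylation under more forcing carbonate conditions should alkylate the one remaining, chelated phenol.

Step 4
Reactants: 4 methoxymethyl 2-methoxy-3,4-bis(methoxymethoxy)-6-methylbenzoate
Product: 5 2-methoxy-3,4-bis(methoxymethoxy)-6-methylbenzoic acid
Conditions: LiOH, THF/H2O, rt; then dilute HCl to pH 4, 0 °C
Reagents that add atoms: lithium hydroxide [Li+].[OH-]
Why: Saponification of the acetal-type MOM ester should be easy despite the two ortho substituents, and the aryl MOM ethers tolerate base and brief mild acidification.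

Step 5
Reactants: 6 methylglyoxal (40% aqueous); 7 tert-butyl (triphenylphosphoranylidene)acetate
Product: 8 tert-butyl (E)-4-oxopent-2-enoate
Conditions: CH2Cl2/H2O, rt
Reagents that add atoms: none
Why: Wittig olefination with a stabilised ylide should take the aldehyde rather than the ketone and give the E-enoate.

Step 6
Reactants: 8 tert-butyl (E)-4-oxopent-2-enoate
Product: 9 tert-butyl (E)-4-(trimethylsilyloxy)penta-2,4-dienoate
Conditions: TMSOTf, Et3N, Et2O, 0 °C
Reagents that add atoms: trimethylsilyl triflate C[Si](C)(C)OS(=O)(=O)C(F)(F)F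
Why: Soft enolisation can involve only the methyl group, so the cross-conjugated 2-silyloxydiene should form with the E-enoate untouched.

Step 7
Reactants: 10 (S)-(+)-carvone
Product: 11 (5S,6S)-6-(hydroxymethyl)carvone (C8a–CH2OH β, trans to isopropenyl)
Conditions: LDA, THF, −78 °C; CH2O (g), −78 to −40 °C; AcOH
Reagents that add atoms: formaldehyde C=O
Why: Kinetic α′-deprotonation at C8a and aldol addition to monomeric formaldehyde should install C1 anti to the isopropenyl group, at a stereocentre that is erased in step 13.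

Step 8
Reactants: 11 (5S,6S)-6-(hydroxymethyl)carvone
Product: 12 TBS ether of 11
Conditions: TBSCl, imidazole, CH2Cl2, rt
Reagents that add atoms: tert-butyldimethylsilyl chloride CC(C)(C)[Si](C)(C)Cl
Why: Standard silylation of the primary alcohol protects the β-hydroxy ketone against retro-aldol cleavage and later oxidation.

Step 9
Reactants: 12 TBS ether of 11
Product: 13 (1S,5S,6S)-allylic alcohol (C8–OH α, cis to isopropenyl)
Conditions: NaBH4, CeCl3·7H2O, MeOH, −20 °C
Reagents that add atoms: none
Why: Luche reduction should give clean 1,2-reduction by axial hydride delivery, which sets the pseudo-equatorial C8 alcohol cis to the isopropenyl group.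

Step 10
Reactants: 13 allylic alcohol
Product: 14 6,7-epoxy alcohol (oxirane O, C8–OH and isopropenyl all α; C7–CH3 β)
Conditions: VO(acac)2 (cat.), t-BuOOH, CH2Cl2, 0 °C to rt
Reagents that add atoms: tert-butyl hydroperoxide CC(C)(C)OO
Why: Vanadium-catalysed hydroxyl-directed epoxidation should oxidise only the allylic C6=C7 alkene, syn to the C8–OH, which sets the C7–O bond on the α face and leaves the isopropenyl group alone.

Step 11
Reactants: 14 6,7-epoxy alcohol; 5 2-methoxy-3,4-bis(methoxymethoxy)-6-methylbenzoic acid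
Product: 15 C6 aroate diol (C6–OCOAr β; C7–OH α; C8–OH α)
Conditions: Ti(Oi-Pr)4, CH2Cl2, rt; aq tartaric acid work-up
Reagents that add atoms: none
Why: Ti(Oi-Pr)4-mediated opening of the 2,3-epoxy alcohol by the carboxylic acid should occur at the distal secondary carbon C6 with SN2 inversion (trans-diaxial, matched with the equatorial isopropenyl group by the Fürst–Plattner rule), which sets C6–O β trans to the retained C7–OH and lets the hindered acid react as an O-nucleophile.

Step 12
Reactants: 15 C6 aroate diol
Product: 16 α-ketol ketone, (6S,7R) in target numbering (isopropenyl α, CH2OTBS β)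
Conditions: DMP, CH2Cl2, rt
Reagents that add atoms: none
Why: Dess–Martin oxidation should convert the only secondary alcohol into the C8 ketone, the tertiary C7–OH being inert.

Step 13
Reactants: 16 α-ketol ketone
Product: 19 enolised 2-(silyloxymethyl)cyclohexane-1,3-dione (6S,7R), via methoxy hydroperoxide 17 (not isolated), via TEMPO ether 18 (not isolated)
Conditions: O3, MeOH, −78 °C; FeSO4·7H2O, TEMPO, −78 °C to rt; mCPBA, CH2Cl2, 0 °C
Reagents that add atoms: TEMPO CC1(C)CCCC(C)(C)N1[O] (the new C4a oxygen); ozone [O-][O+]=O and methanol CO (atoms in 17 only)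
Why: Oxodealkenylation should apply here, since ozonolysis in methanol gives the α-methoxy hydroperoxide, Fe(II) turns it into an alkoxyl radical that fragments by β-scission to the C4a radical, TEMPO traps that radical, and peracid oxidation of the alkoxyamine gives the C4a ketone, so the stereocontrolling isopropenyl group leaves after it has done its work.

Step 14
Reactants: 19 enolised 1,3-dione
Product: 20 C4a enol triflate (vinylogous acyl triflate, C8 ketone)
Conditions: PhNTf2, Et3N, CH2Cl2, 0 °C to rt
Reagents that add atoms: N-phenylbis(trifluoromethanesulfonimide) O=S(=O)(N(c1ccccc1)S(=O)(=O)C(F)(F)F)C(F)(F)F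
Why: Enol triflation of the vinylogous acid should occur on the less hindered C4a oxygen, because the C8 carbonyl is flanked by quaternary C7 and hydrogen-bonded to its hydroxyl.

Step 15
Reactants: 20 C4a enol triflate; 9 tert-butyl (E)-4-(trimethylsilyloxy)penta-2,4-dienoate
Product: 21 open ene-1,5-dione (C4a–CH2–C(=O)–CH=CH–CO2t-Bu; C8a–CH2OTBS)
Conditions: Pd2(dba)3 (cat.), P(t-Bu)3 (cat.), Bu3SnF, CsF, toluene, 80 °C
Reagents that add atoms: none
Why: Palladium-catalysed α-alkenylation of a ketone enolate equivalent (fluoride-promoted coupling of a silyl enol ether through its tin enolate) should join C4a to C4 under nearly neutral conditions, and the dienolate can react only at its CH2 terminus, so the E-4-oxo-enoate arrives intact.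

Step 16
Reactants: 21 open ene-1,5-dione
Product: 24 target CNP0446308.1, via seco hydroxy enedione acid 22 (not isolated), via cyclic hemiketal 23 (not isolated)
Conditions: TFA/CH2Cl2/H2O (10:10:1), 0 °C to rt
Reagents that add atoms: none
Why: Aqueous TFA should cleave the primary TBS ether, both aryl MOM acetals and the tert-butyl ester (22), and the freed C1–OH, held next to the C4 side arm by the ring-locked C8a=C4a alkene, adds to the C3 ketone in a 6-exo-trig closure (23). Acid-catalysed loss of water through the C3 oxocarbenium ion and loss of the doubly activated C4–H then give the C3=C4 enol ether. The closest known reaction type is the cyclodehydration of δ-hydroxy ketones to cyclic enol ethers, the mode by which azaphilone-type pyrans form from ketone–carbinol pairs. No lasting stereocentre is formed (the C3 hemiketal centre is lost again), and C6 and C7 are untouched because C7 is quaternary and the C6–O bond is not ionised under these conditions. The selectivity needed is constitutional, oxygen on C3 and not on C4: the pre-installed C3 carbonyl secures it, whereas hydroalkoxylation of a C3≡C4 alkyne would face 5-exo closure to a fused furan, and the only other hydroxyl (C7–OH) could reach C3 only through a seven-membered ring. Everything before dehydration is reversible, and the O2–C3=C4–C4a=C8a–C8=O push–pull chromophore extended by the E-acrylic acid is the thermodynamic sink.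

**Compound list**
1 | 5-methylpyrogallol | Cc1cc(O)c(O)c(O)c1 | starting material
2 | 2,3,4-trihydroxy-6-methylbenzoic acid | Cc1cc(O)c(O)c(O)c1C(=O)O | intermediate
3 | methoxymethyl 2-hydroxy-3,4-bis(methoxymethoxy)-6-methylbenzoate | Cc1cc(OCOC)c(OCOC)c(O)c1C(=O)OCOC | intermediate
4 | methoxymethyl 2-methoxy-3,4-bis(methoxymethoxy)-6-methylbenzoate | COc1c(OCOC)c(OCOC)cc(C)c1C(=O)OCOC | intermediate
5 | 2-methoxy-3,4-bis(methoxymethoxy)-6-methylbenzoic acid | COc1c(OCOC)c(OCOC)cc(C)c1C(=O)O | intermediate
6 | methylglyoxal | CC(=O)C=O | starting material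
7 | tert-butyl (triphenylphosphoranylidene)acetate | CC(C)(C)OC(=O)C=P(c1ccccc1)(c1ccccc1)c1ccccc1 | starting material
8 | tert-butyl (E)-4-oxopent-2-enoate | CC(=O)/C=C/C(=O)OC(C)(C)C | intermediate
9 | tert-butyl (E)-4-(trimethylsilyloxy)penta-2,4-dienoate | C=C(O[Si](C)(C)C)/C=C/C(=O)OC(C)(C)C | intermediate
10 | (S)-(+)-carvone | CC1=CC[C@H](C(C)=C)CC1=O | starting material
11 | (5S,6S)-6-(hydroxymethyl)carvone | CC1=CC[C@H](C(C)=C)[C@@H](CO)C1=O | intermediate
12 | TBS ether of 11 | CC1=CC[C@H](C(C)=C)[C@@H](CO[Si](C)(C)C(C)(C)C)C1=O | intermediate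
13 | (1S,5S,6S)-allylic alcohol, C8–OH cis to isopropenyl | CC1=CC[C@H](C(C)=C)[C@@H](CO[Si](C)(C)C(C)(C)C)[C@@H]1O | intermediate
14 | 6,7-epoxy alcohol, oxirane, C8–OH and isopropenyl all α | C[C@@]12O[C@@H]1C[C@H](C(C)=C)[C@@H](CO[Si](C)(C)C(C)(C)C)[C@@H]2O | intermediate
15 | C6 aroate diol (C6–O β; C7–OH and C8–OH α) | COc1c(OCOC)c(OCOC)cc(C)c1C(=O)O[C@H]1C[C@H](C(C)=C)[C@@H](CO[Si](C)(C)C(C)(C)C)[C@H](O)[C@]1(C)O | intermediate
16 | α-ketol ketone (6S,7R) | COc1c(OCOC)c(OCOC)cc(C)c1C(=O)O[C@H]1C[C@H](C(C)=C)[C@@H](CO[Si](C)(C)C(C)(C)C)C(=O)[C@]1(C)O | intermediate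
17 | α-methoxy hydroperoxide (side-chain carbon unassigned) | COc1c(OCOC)c(OCOC)cc(C)c1C(=O)O[C@H]1C[C@H](C(C)(OC)OO)[C@@H](CO[Si](C)(C)C(C)(C)C)C(=O)[C@]1(C)O | intermediate
18 | C4a TEMPO ether (C4a epimers) | COc1c(OCOC)c(OCOC)cc(C)c1C(=O)O[C@H]1CC(ON2C(C)(C)CCCC2(C)C)[C@@H](CO[Si](C)(C)C(C)(C)C)C(=O)[C@]1(C)O | intermediate
19 | enolised 1,3-dione (C4a enol, C8 ketone) | COc1c(OCOC)c(OCOC)cc(C)c1C(=O)O[C@H]1CC(O)=C(CO[Si](C)(C)C(C)(C)C)C(=O)[C@]1(C)O | intermediate
20 | C4a enol triflate | COc1c(OCOC)c(OCOC)cc(C)c1C(=O)O[C@H]1CC(OS(=O)(=O)C(F)(F)F)=C(CO[Si](C)(C)C(C)(C)C)C(=O)[C@]1(C)O | intermediate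
21 | open ene-1,5-dione, fully protected | COc1c(OCOC)c(OCOC)cc(C)c1C(=O)O[C@H]1CC(CC(=O)/C=C/C(=O)OC(C)(C)C)=C(CO[Si](C)(C)C(C)(C)C)C(=O)[C@]1(C)O | intermediate
22 | seco hydroxy enedione acid | COc1c(O)c(O)cc(C)c1C(=O)O[C@H]1CC(CC(=O)/C=C/C(=O)O)=C(CO)C(=O)[C@]1(C)O | intermediate
23 | cyclic hemiketal (C3 epimers) | COc1c(O)c(O)cc(C)c1C(=O)O[C@H]1CC2=C(COC(O)(/C=C/C(=O)O)C2)C(=O)[C@]1(C)O | intermediate
24 | CNP0446308.1, (6S,7R) | COc1c(O)c(O)cc(C)c1C(=O)O[C@H]1CC2=C(COC(/C=C/C(=O)O)=C2)C(=O)[C@]1(C)O | target

Total step count: 16. Longest linear sequence: 10 steps (steps 7–16, from 10).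

**Steps most likely to fail**

Step 15. Transmetalation of the cross-conjugated tin dienolate may be slow, the 4-oxo-enoate may oligomerise, or fluoride may trigger vinylogous loss of the aroate.
The fallback sets out from 20 and returns at 24.
Negishi-type coupling of 20 with the Reformatsky reagent of methyl bromoacetate (Pd(PPh3)4, THF) should give the C4a acetic ester F1.
HF·pyridine frees the C1 alcohol, which lactonises to the δ-lactone F2, so the pyran ring closes as an acyl O2–C3 bond.
The vinylogously acidic lactone is enol-triflated (PhNTf2, Et3N) to the ketene acetal triflate F3.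
A Heck reaction with tert-butyl acrylate installs the E-acrylate and gives the protected pyran F4, and TFA then gives 24.

Step 13. Ozone may attack the electron-rich arene, the aminoxyl group may undergo β-elimination before it is oxidised, or the 2-(silyloxymethyl)-1,3-dione may lose silanol.
The fallback sets out from 16 and returns at 19, and it uses the elimination on purpose.
The same ozonolysis gives 17, after which Cu(OAc)2/FeSO4 turns the C4a radical into the alkene, which after conjugation is the enone F5.
Copper-catalysed conjugate borylation (B2pin2, CuCl, NaOt-Bu, MeOH) gives the β-boryl ketone F6, NaBO3 gives the β-hydroxy ketone F7, and Dess–Martin oxidation gives 19.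

Step 16. The free catechol may capture the released formaldehyde, acid may promote loss of the C6 aroate, or dehydration may stay incomplete.
The fallback sets out from 21 and returns at 24.
Buffered HF·pyridine removes only the silyl ether and gives the protected hydroxy enedione F8.
An intramolecular Mitsunobu etherification (PPh3, DIAD), in which the acidic C3 enol oxygen displaces the activated C1 oxygen, closes the other C–O bond (O2–C1) without acid and gives F4.
The MOM ethers and the tert-butyl ester are then removed with TMSOTf/2,6-lutidine and aqueous work-up.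

**Further compounds**
F1 | step 15 | C4a acetic acid methyl ester | COc1c(OCOC)c(OCOC)cc(C)c1C(=O)O[C@H]1CC(CC(=O)OC)=C(CO[Si](C)(C)C(C)(C)C)C(=O)[C@]1(C)O
F2 | step 15 | δ-lactone (3-oxo-isochromane core) | COc1c(OCOC)c(OCOC)cc(C)c1C(=O)O[C@H]1CC2=C(COC(=O)C2)C(=O)[C@]1(C)O
F3 | step 15 | ketene acetal triflate | COc1c(OCOC)c(OCOC)cc(C)c1C(=O)O[C@H]1CC2=C(COC(OS(=O)(=O)C(F)(F)F)=C2)C(=O)[C@]1(C)O
F4 | step 15 | protected pyran (bis-MOM, tert-butyl ester) | COc1c(OCOC)c(OCOC)cc(C)c1C(=O)O[C@H]1CC2=C(COC(/C=C/C(=O)OC(C)(C)C)=C2)C(=O)[C@]1(C)O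
F5 | step 13 | 2-(silyloxymethyl)cyclohexenone | COc1c(OCOC)c(OCOC)cc(C)c1C(=O)O[C@H]1CC=C(CO[Si](C)(C)C(C)(C)C)C(=O)[C@]1(C)O
F6 | step 13 | β-boryl ketone (C4a/C8a epimers) | COc1c(OCOC)c(OCOC)cc(C)c1C(=O)O[C@H]1CC(B2OC(C)(C)C(C)(C)O2)C(CO[Si](C)(C)C(C)(C)C)C(=O)[C@]1(C)O
F7 | step 13 | β-hydroxy ketone (C4a/C8a epimers) | COc1c(OCOC)c(OCOC)cc(C)c1C(=O)O[C@H]1CC(O)C(CO[Si](C)(C)C(C)(C)C)C(=O)[C@]1(C)O
F8 | step 16 | protected hydroxy enedione | COc1c(OCOC)c(OCOC)cc(C)c1C(=O)O[C@H]1CC(CC(=O)/C=C/C(=O)OC(C)(C)C)=C(CO)C(=O)[C@]1(C)O
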